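**Retrosynthetic overview**
1. Target ⇐ chemoselective oxidation of C14–OH ⇐ global desilylation ⇐ inverting (Mitsunobu) isovalerate formation at C8 ⇐ trans-fused macrocyclic 8α-alcohol.
2. Key disconnection C7–C8: the ten-membered carbocycle is closed last by a Cr(II)-mediated intramolecular SE2′ allylation of a C8 aldehyde by a preformed 3-(bromomethyl)butenolide (C13–Br); one operation closes the ring, sets C7 and C8 and unveils the C11=C13 methylene.
3. Enabling feature: the C8 carbinol is homoallylic to the exocyclic C11=C13 bond through C7 of the γ-lactone ring (O8 and the C12 carbonyl are 1,4-related, so C7 and C8 are both acceptor carbons and are joined with polarity reversal); the two ring-cis trisubstituted olefins C4=C5 and C1=C10 of the ten-membered ring fold the open chain.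
4. Seco-aldehyde ⇐ butenolide by ring-closing metathesis of a C6 2-(bromomethyl)acrylate onto a C7 vinyl group ⇐ chain from two E-selective Horner–Wadsworth–Emmons olefinations with (S)-α-oxy aldehydes (C1=C10 from an acyclic phosphonate, C4=C5 from an α-phosphono-γ-lactone made by epoxide opening); the ester and lactone carbonyls become C14 and C15.
5. Ring order: γ-lactone (as butenolide) first, ten-membered carbocycle last.

Key step: step 19

Remark: position labels C1–C15 are those of the germacrane skeleton of the target (ten-membered ring C1–C10; lactone C6–O–C12(=O)–C11(=C13)–C7; C14 on C10; C15 on C4) and are used for all intermediates.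
Assumption: 2, 4 and 13 are taken as catalogue compounds, and the ring closure is assumed to follow the closed chair model of allylchromium additions, which predicts the 8S (8α) alcohol; the ester is therefore introduced with inversion.

Step 1
Reactants: 1 triethyl phosphonoacetate; 2 4-methoxybenzyl 2-bromoethyl ether
Product: 3 ethyl 2-(diethoxyphosphoryl)-4-(4-methoxybenzyloxy)butanoate (racemic)
Conditions: NaH, DMF, 0 °C; then 2, NaI (cat.), 60 °C
Reagents that add atoms: none
Why: C-alkylation of the sodium phosphonoacetate carbanion with a primary bromide (iodide-assisted SN2) is the standard entry to α-substituted Horner–Wadsworth–Emmons reagents, and the new stereocentre is destroyed in step 2 so the racemate serves.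

Step 2
Reactants: 3 phosphonate; 4 (S)-2,2-dimethyl-1,3-dioxolane-4-carbaldehyde
Product: 5 ethyl (E)-3-[(4R)-2,2-dimethyl-1,3-dioxolan-4-yl]-2-[2-(4-methoxybenzyloxy)ethyl]prop-2-enoate
Conditions: LiCl, DBU, MeCN, 0 °C → rt
Reagents that add atoms: none
Why: Horner–Wadsworth–Emmons olefination under Masamune–Roush conditions should give the trisubstituted (E)-enoate (C2 trans to the ester carbon, the future C14) as the usual outcome for stabilised α-alkyl phosphonates, and the mild base spares the α-alkoxy stereocentre of 4 that becomes C2.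

Step 3
Reactants: 5 enoate
Product: 6 (E)-3-[(4R)-2,2-dimethyl-1,3-dioxolan-4-yl]-2-[2-(4-methoxybenzyloxy)ethyl]prop-2-en-1-ol
Conditions: DIBAL-H, CH2Cl2, −78 °C; Rochelle salt
Reagents that add atoms: none
Why: DIBAL-H 1,2-reduction of the conjugated ester gives the allylic alcohol (C14–OH) while acetonide and PMB ether are inert.

Step 4
Reactants: 6 allylic alcohol
Product: 7 tert-butyl{(E)-3-[(4R)-2,2-dimethyl-1,3-dioxolan-4-yl]-2-[2-(4-methoxybenzyloxy)ethyl]prop-2-enyloxy}diphenylsilane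
Conditions: TBDPSCl, imidazole, DMF, rt
Reagents that add atoms: tert-butyl(chloro)diphenylsilane (TBDPSCl), CC(C)(C)[Si](Cl)(c1ccccc1)c1ccccc1
Why: Silylation of the primary allylic alcohol with the acid-robust TBDPS group, chosen to survive the acetal hydrolysis of step 5 and every step up to the final desilylation.

Step 5
Reactants: 7 silyl ether
Product: 8 (2R,3E)-4-[(tert-butyldiphenylsilyloxy)methyl]-6-(4-methoxybenzyloxy)hex-3-ene-1,2-diol
Conditions: AcOH/H2O (4:1), rt
Reagents that add atoms: none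
Why: Acid-catalysed hydrolysis of the terminal isopropylidene acetal, to which TBDPS and PMB ethers are stable.

Step 6
Reactants: 8 diol
Product: 10 (2R)-2-{(1E)-2-[(tert-butyldiphenylsilyloxy)methyl]-4-(4-methoxybenzyloxy)but-1-enyl}oxirane, via primary monotosylate 9 (not isolated)
Conditions: TsCl, Et3N, Bu2SnO (cat.), CH2Cl2, 0 °C; then K2CO3, MeOH, rt
Reagents that add atoms: none
Why: Stannylene-catalysed sulfonylation is selective for the primary hydroxyl and the secondary alkoxide then closes the epoxide by intramolecular SN2 at C3, so the C2–O bond and its configuration are retained.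

Step 7
Reactants: 10 epoxide; 1 triethyl phosphonoacetate
Product: 12 diethyl [(5S)-5-{(1E)-2-[(tert-butyldiphenylsilyloxy)methyl]-4-(4-methoxybenzyloxy)but-1-enyl}-2-oxotetrahydrofuran-3-yl]phosphonate (C3 epimers), via ring-opened sodium γ-alkoxide 11 (not isolated)
Conditions: NaH, toluene, rt; then 10, 90 °C
Reagents that add atoms: none
Why: The stabilised phosphonoacetate carbanion should open the epoxide at the unhindered terminal carbon (SN2 at C3, not SN2′) and the released γ-alkoxide lactonises onto the ethyl ester, the known epoxide route to α-phosphono-γ-butyrolactones; C2 is not touched.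

Step 8
Reactants: 13 (S)-but-3-ene-1,2-diol
Product: 14 (S)-3,4-bis(triethylsilyloxy)but-1-ene
Conditions: TESCl, imidazole, CH2Cl2, 0 °C → rt
Reagents that add atoms: chlorotriethylsilane (TESCl), CC[Si](Cl)(CC)CC
Why: Exhaustive silylation of the commercial diol, whose stereocentre becomes C6.

Step 9
Reactants: 14 bis-silyl ether
Product: 15 (S)-2-(triethylsilyloxy)but-3-enal
Conditions: (COCl)2, DMSO, CH2Cl2, −78 °C; then Et3N, −78 → −40 °C; used crude
Reagents that add atoms: none
Why: Under Swern conditions a primary triethylsilyl ether is cleaved and oxidised in preference to a secondary one, giving the α-silyloxy aldehyde directly, and low temperature with immediate use guards the enolisable stereocentre.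

Step 10
Reactants: 12 phosphonolactone; 15 aldehyde
Product: 16 (3E,5S)-5-{(1E)-2-[(tert-butyldiphenylsilyloxy)methyl]-4-(4-methoxybenzyloxy)but-1-enyl}-3-[(2S)-2-(triethylsilyloxy)but-3-enylidene]dihydrofuran-2(3H)-one
Conditions: LiCl, DBU (slightly less than 12), MeCN, 0 °C
Reagents that add atoms: none
Why: Horner–Wadsworth–Emmons olefination of the cyclic phosphonate should give the (E)-alkylidene lactone (C6 trans to the lactone carbonyl, the future C15), and the Masamune–Roush conditions keep the medium mild enough for the enolisable aldehyde.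

Step 11
Reactants: 16 alkylidene lactone
Product: 17 (3S,4E,7S,8E)-9-[(tert-butyldiphenylsilyloxy)methyl]-5-(hydroxymethyl)-11-(4-methoxybenzyloxy)-3-(triethylsilyloxy)undeca-1,4,8-trien-7-ol
Conditions: DIBAL-H (excess), CH2Cl2, −78 → 0 °C; Rochelle salt
Reagents that add atoms: none
Why: Excess DIBAL-H reduces the unsaturated lactone by 1,2-addition to the allylic 1,4-diol (C15–OH and C2–OH) without touching silyl or PMB ethers.

Step 12
Reactants: 17 diol
Product: 18 (3S,4E,7S,8E)-5-(acetoxymethyl)-9-[(tert-butyldiphenylsilyloxy)methyl]-11-(4-methoxybenzyloxy)-3-(triethylsilyloxy)undeca-1,4,8-trien-7-ol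
Conditions: AcCl, 2,4,6-collidine, CH2Cl2, −78 °C
Reagents that add atoms: acetyl chloride, CC(=O)Cl
Why: Acetyl chloride with a hindered pyridine base at low temperature acylates primary alcohols much faster than secondary ones, which fixes the C15 acetate after all hydride steps are over.

Step 13
Reactants: 18 monoacetate
Product: 19 (3S,4E,7S,8E)-5-(acetoxymethyl)-7-(tert-butyldimethylsilyloxy)-9-[(tert-butyldiphenylsilyloxy)methyl]-11-(4-methoxybenzyloxy)-3-(triethylsilyloxy)undeca-1,4,8-triene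
Conditions: TBSOTf, 2,6-lutidine, CH2Cl2, −78 °C
Reagents that add atoms: tert-butyldimethylsilyl trifluoromethanesulfonate (TBSOTf), CC(C)(C)[Si](C)(C)OS(=O)(=O)C(F)(F)F
Why: Silyl triflate silylation of the remaining secondary allylic alcohol (C2–OH) proceeds without affecting acetate or the other ethers.

Step 14
Reactants: 19 tris-silyl ether
Product: 20 (3S,4E,7S,8E)-5-(acetoxymethyl)-7-(tert-butyldimethylsilyloxy)-9-[(tert-butyldiphenylsilyloxy)methyl]-11-(4-methoxybenzyloxy)undeca-1,4,8-trien-3-ol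
Conditions: PPTS (cat.), MeOH/CH2Cl2 (1:1), 0 °C
Reagents that add atoms: none
Why: Acid-catalysed methanolysis removes a triethylsilyl ether far faster than TBS or TBDPS ethers, so only the C6 hydroxyl is freed.

Step 15
Reactants: 20 alcohol; 21 2-(bromomethyl)acrylic acid
Product: 22 (3S,4E,7S,8E)-5-(acetoxymethyl)-7-(tert-butyldimethylsilyloxy)-9-[(tert-butyldiphenylsilyloxy)methyl]-11-(4-methoxybenzyloxy)undeca-1,4,8-trien-3-yl 2-(bromomethyl)acrylate
Conditions: DIC, DMAP (cat.), CH2Cl2, 0 °C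
Reagents that add atoms: none
Why: Carbodiimide (Steglich) esterification of the secondary alcohol, run cold with only catalytic DMAP to limit attack on the allylic bromide.

Step 16
Reactants: 22 ester
Product: 23 (5R)-5-{(1E,4S,5E)-2-(acetoxymethyl)-4-(tert-butyldimethylsilyloxy)-6-[(tert-butyldiphenylsilyloxy)methyl]-8-(4-methoxybenzyloxy)octa-1,5-dienyl}-3-(bromomethyl)furan-2(5H)-one
Conditions: Grubbs II (10 mol %), CH2Cl2 (5 mM), 40 °C
Reagents that add atoms: none
Why: Ring-closing metathesis of an allylic acrylate-type ester to a butenolide: the catalyst loads on the terminal vinyl group and five-membered closure onto the 1,1-disubstituted acrylate olefin should outrun reaction with the hindered trisubstituted olefins.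

Step 17
Reactants: 23 PMB ether
Product: 24 (5R)-5-{(1E,4S,5E)-2-(acetoxymethyl)-4-(tert-butyldimethylsilyloxy)-6-[(tert-butyldiphenylsilyloxy)methyl]-8-hydroxyocta-1,5-dienyl}-3-(bromomethyl)furan-2(5H)-one
Conditions: DDQ, CH2Cl2/pH 7 buffer (10:1), 0 °C
Reagents that add atoms: none
Why: Oxidative cleavage of the PMB ether by DDQ under buffered conditions leaves silyl ethers, acetate and the allylic bromide intact.

Step 18
Reactants: 24 alcohol
Product: 25 (5R)-5-{(1E,4S,5E)-2-(acetoxymethyl)-4-(tert-butyldimethylsilyloxy)-6-[(tert-butyldiphenylsilyloxy)methyl]-8-oxoocta-1,5-dienyl}-3-(bromomethyl)furan-2(5H)-one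
Conditions: Dess–Martin periodinane, NaHCO3, CH2Cl2, 0 °C; used crude
Reagents that add atoms: none
Why: Buffered Dess–Martin oxidation gives the β,γ-unsaturated aldehyde without acid or base strong enough to move the C1=C10 bond into conjugation.

Step 19
Reactants: 25 seco-aldehyde
Product: 27 (2S,6R,7R,8S)-15-acetoxy-2-(tert-butyldimethylsilyloxy)-14-(tert-butyldiphenylsilyloxy)-8-hydroxygermacra-1(10)E,4E,11(13)-trien-12,6-olide, via allylchromium(III) species 26 (not isolated)
Conditions: CrCl2 (10 equiv), THF, rt, 25 added by syringe pump over 12 h (final 1 mM); aq. NH4Cl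
Reagents that add atoms: none
Why: Two Cr(II) ions reduce the allylic C13–Br bond to an allylchromium(III) (26), whose γ-carbon C7 adds to the C8 aldehyde through a closed six-membered chair transition state (SE2′), which moves the double bond out to C11=C13 and so creates the α-methylene lactone together with the C7–C8 bond. The closest known reactions are the Cr(II)-mediated Nozaki–Hiyama macrocyclisation of ω-formyl 2-(bromomethyl)acrylates to ten-membered germacranolide rings and the intermolecular metal-mediated allylation of aldehydes with 3-(bromomethyl)furan-2(5H)-ones. The ten-membered carbocycle is closed by a 10-exo-trig addition onto the preformed lactone, the two ring-cis trisubstituted olefins (C4=C5, C1=C10) holding the chain ends close. C7 is controlled by the C6 stereocentre, because the tethered aldehyde can reach C7 without eclipsing the C5–C6–C7–C8 torsion only on the butenolide face anti to the C5 substituent, which should give the trans-fused (7R) lactone. C8 is controlled by the ring-fixed E-type allyl geometry (C6 trans to C13) in the chair with the C9 chain equatorial, which should give the anti (8S, 8α) alcohol with H7 and H8 antiperiplanar, the epimer wanted for the inverting esterification of step 20. The step needs ring closure to beat intermolecular coupling and protonation (secured by slow addition to excess CrCl2 at high dilution), and γ- over α-attack and aldehyde over ester selectivity (both inherent to allylchromium reagents).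

Step 20
Reactants: 27 8α-alcohol
Product: 28 (2S,6R,7R,8R)-15-acetoxy-2-(tert-butyldimethylsilyloxy)-14-(tert-butyldiphenylsilyloxy)-8-(3-methylbutanoyloxy)germacra-1(10)E,4E,11(13)-trien-12,6-olide
Conditions: 3-methylbutanoic acid, PPh3, DIAD, toluene, 0 °C → rt
Reagents that add atoms: 3-methylbutanoic acid (isovaleric acid), CC(C)CC(=O)O
Why: Mitsunobu esterification of the only free hydroxyl should install the isovalerate by SN2 with inversion, converting 8S into the 8R configuration of the target.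

Step 21
Reactants: 28 bis-silyl ether
Product: 29 (2S,6R,7R,8R)-15-acetoxy-2,14-dihydroxy-8-(3-methylbutanoyloxy)germacra-1(10)E,4E,11(13)-trien-12,6-olide
Conditions: HF·pyridine, pyridine, THF, 0 °C → rt
Reagents that add atoms: none
Why: Buffered fluoride desilylation removes the secondary TBS and the primary TBDPS ether without the basicity that would endanger the α-methylene lactone or the esters.

Step 22
Reactants: 29 diol
Product: 30 (2S,6R,7R,8R)-15-acetoxy-2-hydroxy-8-(3-methylbutanoyloxy)-14-oxogermacra-1(10)E,4E,11(13)-trien-12,6-olide (CNP0524123.1)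
Conditions: TEMPO (0.2 equiv), PhI(OAc)2 (1.2 equiv), CH2Cl2, rt
Reagents that add atoms: none
Why: The oxoammonium oxidation (TEMPO/PhI(OAc)2) is selective for primary over secondary alcohols, so the primary allylic C14–OH should give the enal while C2–OH stays, and the E geometry (C2 trans to the formyl group) precludes lactol formation.

**Compound list**
1 | triethyl phosphonoacetate | CCOC(=O)CP(=O)(OCC)OCC | starting material
2 | 4-methoxybenzyl 2-bromoethyl ether | COc1ccc(COCCBr)cc1 | starting material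
3 | ethyl 2-(diethoxyphosphoryl)-4-(4-methoxybenzyloxy)butanoate (racemic) | CCOC(=O)C(CCOCc1ccc(OC)cc1)P(=O)(OCC)OCC | intermediate
4 | (S)-2,2-dimethyl-1,3-dioxolane-4-carbaldehyde | O=C[C@@H]1COC(C)(C)O1 | starting material
5 | ethyl (E)-3-[(4R)-2,2-dimethyl-1,3-dioxolan-4-yl]-2-[2-(4-methoxybenzyloxy)ethyl]prop-2-enoate | CC1(C)OC[C@H](O1)/C=C(/C(=O)OCC)CCOCc1ccc(OC)cc1 | intermediate
6 | (E)-3-[(4R)-2,2-dimethyl-1,3-dioxolan-4-yl]-2-[2-(4-methoxybenzyloxy)ethyl]prop-2-en-1-ol | CC1(C)OC[C@H](O1)/C=C(/CO)CCOCc1ccc(OC)cc1 | intermediate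
7 | tert-butyl{(E)-3-[(4R)-2,2-dimethyl-1,3-dioxolan-4-yl]-2-[2-(4-methoxybenzyloxy)ethyl]prop-2-enyloxy}diphenylsilane | CC1(C)OC[C@H](O1)/C=C(/CO[Si](c1ccccc1)(c1ccccc1)C(C)(C)C)CCOCc1ccc(OC)cc1 | intermediate
8 | (2R,3E)-4-[(tert-butyldiphenylsilyloxy)methyl]-6-(4-methoxybenzyloxy)hex-3-ene-1,2-diol | OC[C@H](O)/C=C(/CO[Si](c1ccccc1)(c1ccccc1)C(C)(C)C)CCOCc1ccc(OC)cc1 | intermediate
9 | (2R,3E)-4-[(tert-butyldiphenylsilyloxy)methyl]-2-hydroxy-6-(4-methoxybenzyloxy)hex-3-enyl 4-methylbenzenesulfonate | Cc1ccc(cc1)S(=O)(=O)OC[C@H](O)/C=C(/CO[Si](c1ccccc1)(c1ccccc1)C(C)(C)C)CCOCc1ccc(OC)cc1 | intermediate (not isolated)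
10 | (2R)-2-{(1E)-2-[(tert-butyldiphenylsilyloxy)methyl]-4-(4-methoxybenzyloxy)but-1-enyl}oxirane | C1[C@H](O1)/C=C(/CO[Si](c1ccccc1)(c1ccccc1)C(C)(C)C)CCOCc1ccc(OC)cc1 | intermediate
11 | ethyl (4S,5E)-6-[(tert-butyldiphenylsilyloxy)methyl]-2-(diethoxyphosphoryl)-4-hydroxy-8-(4-methoxybenzyloxy)oct-5-enoate (formed as its sodium alkoxide; C2 epimers) | CCOC(=O)C(C[C@H](O)/C=C(/CO[Si](c1ccccc1)(c1ccccc1)C(C)(C)C)CCOCc1ccc(OC)cc1)P(=O)(OCC)OCC | intermediate (not isolated)
12 | diethyl [(5S)-5-{(1E)-2-[(tert-butyldiphenylsilyloxy)methyl]-4-(4-methoxybenzyloxy)but-1-enyl}-2-oxotetrahydrofuran-3-yl]phosphonate (C3 epimers) | CCOP(=O)(OCC)C1C[C@H](OC1=O)/C=C(/CO[Si](c1ccccc1)(c1ccccc1)C(C)(C)C)CCOCc1ccc(OC)cc1 | intermediate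
13 | (S)-but-3-ene-1,2-diol | C=C[C@H](O)CO | starting material
14 | (S)-3,4-bis(triethylsilyloxy)but-1-ene | C=C[C@H](O[Si](CC)(CC)CC)CO[Si](CC)(CC)CC | intermediate
15 | (S)-2-(triethylsilyloxy)but-3-enal | C=C[C@H](O[Si](CC)(CC)CC)C=O | intermediate
16 | (3E,5S)-5-{(1E)-2-[(tert-butyldiphenylsilyloxy)methyl]-4-(4-methoxybenzyloxy)but-1-enyl}-3-[(2S)-2-(triethylsilyloxy)but-3-enylidene]dihydrofuran-2(3H)-one | C=C[C@H](O[Si](CC)(CC)CC)/C=C1\C[C@H](OC1=O)/C=C(/CO[Si](c1ccccc1)(c1ccccc1)C(C)(C)C)CCOCc1ccc(OC)cc1 | intermediate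
17 | (3S,4E,7S,8E)-9-[(tert-butyldiphenylsilyloxy)methyl]-5-(hydroxymethyl)-11-(4-methoxybenzyloxy)-3-(triethylsilyloxy)undeca-1,4,8-trien-7-ol | C=C[C@H](O[Si](CC)(CC)CC)/C=C(/CO)C[C@H](O)/C=C(/CO[Si](c1ccccc1)(c1ccccc1)C(C)(C)C)CCOCc1ccc(OC)cc1 | intermediate
18 | (3S,4E,7S,8E)-5-(acetoxymethyl)-9-[(tert-butyldiphenylsilyloxy)methyl]-11-(4-methoxybenzyloxy)-3-(triethylsilyloxy)undeca-1,4,8-trien-7-ol | C=C[C@H](O[Si](CC)(CC)CC)/C=C(/COC(C)=O)C[C@H](O)/C=C(/CO[Si](c1ccccc1)(c1ccccc1)C(C)(C)C)CCOCc1ccc(OC)cc1 | intermediate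
19 | (3S,4E,7S,8E)-5-(acetoxymethyl)-7-(tert-butyldimethylsilyloxy)-9-[(tert-butyldiphenylsilyloxy)methyl]-11-(4-methoxybenzyloxy)-3-(triethylsilyloxy)undeca-1,4,8-triene | C=C[C@H](O[Si](CC)(CC)CC)/C=C(/COC(C)=O)C[C@H](O[Si](C)(C)C(C)(C)C)/C=C(/CO[Si](c1ccccc1)(c1ccccc1)C(C)(C)C)CCOCc1ccc(OC)cc1 | intermediate
20 | (3S,4E,7S,8E)-5-(acetoxymethyl)-7-(tert-butyldimethylsilyloxy)-9-[(tert-butyldiphenylsilyloxy)methyl]-11-(4-methoxybenzyloxy)undeca-1,4,8-trien-3-ol | C=C[C@H](O)/C=C(/COC(C)=O)C[C@H](O[Si](C)(C)C(C)(C)C)/C=C(/CO[Si](c1ccccc1)(c1ccccc1)C(C)(C)C)CCOCc1ccc(OC)cc1 | intermediate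
21 | 2-(bromomethyl)acrylic acid | C=C(CBr)C(=O)O | starting material
22 | (3S,4E,7S,8E)-5-(acetoxymethyl)-7-(tert-butyldimethylsilyloxy)-9-[(tert-butyldiphenylsilyloxy)methyl]-11-(4-methoxybenzyloxy)undeca-1,4,8-trien-3-yl 2-(bromomethyl)acrylate | C=C[C@H](OC(=O)C(=C)CBr)/C=C(/COC(C)=O)C[C@H](O[Si](C)(C)C(C)(C)C)/C=C(/CO[Si](c1ccccc1)(c1ccccc1)C(C)(C)C)CCOCc1ccc(OC)cc1 | intermediate
23 | (5R)-5-{(1E,4S,5E)-2-(acetoxymethyl)-4-(tert-butyldimethylsilyloxy)-6-[(tert-butyldiphenylsilyloxy)methyl]-8-(4-methoxybenzyloxy)octa-1,5-dienyl}-3-(bromomethyl)furan-2(5H)-one | O=C1O[C@H](/C=C(/COC(C)=O)C[C@H](O[Si](C)(C)C(C)(C)C)/C=C(/CO[Si](c2ccccc2)(c2ccccc2)C(C)(C)C)CCOCc2ccc(OC)cc2)C=C1CBr | intermediate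
24 | (5R)-5-{(1E,4S,5E)-2-(acetoxymethyl)-4-(tert-butyldimethylsilyloxy)-6-[(tert-butyldiphenylsilyloxy)methyl]-8-hydroxyocta-1,5-dienyl}-3-(bromomethyl)furan-2(5H)-one | O=C1O[C@H](/C=C(/COC(C)=O)C[C@H](O[Si](C)(C)C(C)(C)C)/C=C(/CO[Si](c2ccccc2)(c2ccccc2)C(C)(C)C)CCO)C=C1CBr | intermediate
25 | (5R)-5-{(1E,4S,5E)-2-(acetoxymethyl)-4-(tert-butyldimethylsilyloxy)-6-[(tert-butyldiphenylsilyloxy)methyl]-8-oxoocta-1,5-dienyl}-3-(bromomethyl)furan-2(5H)-one | O=C1O[C@H](/C=C(/COC(C)=O)C[C@H](O[Si](C)(C)C(C)(C)C)/C=C(/CO[Si](c2ccccc2)(c2ccccc2)C(C)(C)C)CC=O)C=C1CBr | intermediate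
26 | allylchromium(III) dichloride of 25 (Cr on C13, THF-solvated) | O=C1O[C@H](/C=C(/COC(C)=O)C[C@H](O[Si](C)(C)C(C)(C)C)/C=C(/CO[Si](c2ccccc2)(c2ccccc2)C(C)(C)C)CC=O)C=C1C[Cr](Cl)Cl | intermediate (not isolated)
27 | (2S,6R,7R,8S)-15-acetoxy-2-(tert-butyldimethylsilyloxy)-14-(tert-butyldiphenylsilyloxy)-8-hydroxygermacra-1(10)E,4E,11(13)-trien-12,6-olide | C=C1C(=O)O[C@@H]2/C=C(/COC(C)=O)C[C@H](O[Si](C)(C)C(C)(C)C)/C=C(/CO[Si](c3ccccc3)(c3ccccc3)C(C)(C)C)C[C@H](O)[C@@H]12 | intermediate
28 | (2S,6R,7R,8R)-15-acetoxy-2-(tert-butyldimethylsilyloxy)-14-(tert-butyldiphenylsilyloxy)-8-(3-methylbutanoyloxy)germacra-1(10)E,4E,11(13)-trien-12,6-olide | C=C1C(=O)O[C@@H]2/C=C(/COC(C)=O)C[C@H](O[Si](C)(C)C(C)(C)C)/C=C(/CO[Si](c3ccccc3)(c3ccccc3)C(C)(C)C)C[C@@H](OC(=O)CC(C)C)[C@@H]12 | intermediate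
29 | (2S,6R,7R,8R)-15-acetoxy-2,14-dihydroxy-8-(3-methylbutanoyloxy)germacra-1(10)E,4E,11(13)-trien-12,6-olide | C=C1C(=O)O[C@@H]2/C=C(/COC(C)=O)C[C@H](O)/C=C(/CO)C[C@@H](OC(=O)CC(C)C)[C@@H]12 | intermediate
30 | (2S,6R,7R,8R)-15-acetoxy-2-hydroxy-8-(3-methylbutanoyloxy)-14-oxogermacra-1(10)E,4E,11(13)-trien-12,6-olide (CNP0524123.1) | C=C1C(=O)O[C@@H]2/C=C(/COC(C)=O)C[C@H](O)/C=C(/C=O)C[C@@H](OC(=O)CC(C)C)[C@@H]12 | target

**Step count and risks**
Total step count: 22. Longest linear sequence: 20 steps (steps 1–7 and 10–22); steps 8–9 form the short branch to aldehyde 15.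

The three steps most likely to fail:

1. Step 19 (ring closure). Ring closure may be outrun by intermolecular allylation or by reduction and protonation of the allylchromium, and the Lewis-acidic Cr(III) medium may move the C1=C10 bond of 25 into conjugation with the aldehyde before the C–C bond forms. The fallback sets out from 24 and comes back at 27; it separates metalation from ring closure by using an isolable allylboron nucleophile. Pd-catalysed borylation of the allylic bromide of 24 (B2pin2, Pd2(dba)3 cat., THF, rt) should give the allylboronate alcohol F1. Dess–Martin oxidation gives the boronate aldehyde F2. Sc(OTf)3-catalysed intramolecular allylboration at 1 mM in toluene closes the same C7–C8 bond through the same chair array to the cyclic borate F3, which aqueous work-up hydrolyses to 27.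

2. Step 20 (inverting esterification). The activated C8 oxyphosphonium sits next to the ring fusion and may undergo E2 elimination toward C9 or C7 instead of substitution, or may not be displaced by the weakly acidic aliphatic acid. The fallback sets out from 27 and comes back at 28; it inverts C8 by oxidation and reduction instead of SN2. Buffered Dess–Martin oxidation of 27 gives the 8-ketone F4. Immediate Luche reduction (NaBH4, CeCl3, MeOH, −78 °C), in which hydride should enter from the more open α-face flanked by H7, gives the 8β-alcohol F5. Acylation with isovaleric anhydride (Et3N, DMAP cat., CH2Cl2) gives 28.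

3. Step 10 (olefination with aldehyde 15). Base-mediated enolisation of the α-silyloxy-β,γ-unsaturated aldehyde may erode the C6 configuration and move the vinyl double bond into conjugation, and E-selectivity may be incomplete. The fallback sets out from 10 and comes back at 16; it replaces the phosphonate olefination by aldol addition and elimination, so the aldehyde meets base only at −78 °C. Epoxide 10 is opened with sodium diethyl malonate (NaOEt, EtOH, 60 °C) with lactonisation to the α-ethoxycarbonyl lactone F6. Krapcho dealkoxycarbonylation (LiCl, wet DMSO, 130 °C) gives the γ-lactone F7. Its lithium enolate (LDA, THF, −78 °C) adds to 15 within minutes to give the aldol adduct F8. Mesylation (MsCl, Et3N, 0 °C) to the mesylate F9 and E1cB elimination with DBU should give the (E)-alkylidene lactone 16.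

**Further compounds**
F1 | step 19 | (5R)-5-{(1E,4S,5E)-2-(acetoxymethyl)-4-(tert-butyldimethylsilyloxy)-6-[(tert-butyldiphenylsilyloxy)methyl]-8-hydroxyocta-1,5-dienyl}-3-[(4,4,5,5-tetramethyl-1,3,2-dioxaborolan-2-yl)methyl]furan-2(5H)-one | O=C1O[C@H](/C=C(/COC(C)=O)C[C@H](O[Si](C)(C)C(C)(C)C)/C=C(/CO[Si](c2ccccc2)(c2ccccc2)C(C)(C)C)CCO)C=C1CB1OC(C)(C)C(C)(C)O1
F2 | step 19 | (5R)-5-{(1E,4S,5E)-2-(acetoxymethyl)-4-(tert-butyldimethylsilyloxy)-6-[(tert-butyldiphenylsilyloxy)methyl]-8-oxoocta-1,5-dienyl}-3-[(4,4,5,5-tetramethyl-1,3,2-dioxaborolan-2-yl)methyl]furan-2(5H)-one | O=C1O[C@H](/C=C(/COC(C)=O)C[C@H](O[Si](C)(C)C(C)(C)C)/C=C(/CO[Si](c2ccccc2)(c2ccccc2)C(C)(C)C)CC=O)C=C1CB1OC(C)(C)C(C)(C)O1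
F3 | step 19 | 8-O-(4,4,5,5-tetramethyl-1,3,2-dioxaborolan-2-yl) derivative of 27 (not isolated) | C=C1C(=O)O[C@@H]2/C=C(/COC(C)=O)C[C@H](O[Si](C)(C)C(C)(C)C)/C=C(/CO[Si](c3ccccc3)(c3ccccc3)C(C)(C)C)C[C@H](OB3OC(C)(C)C(C)(C)O3)[C@@H]12
F4 | step 20 | (2S,6R,7S)-15-acetoxy-2-(tert-butyldimethylsilyloxy)-14-(tert-butyldiphenylsilyloxy)-8-oxogermacra-1(10)E,4E,11(13)-trien-12,6-olide | C=C1C(=O)O[C@@H]2/C=C(/COC(C)=O)C[C@H](O[Si](C)(C)C(C)(C)C)/C=C(/CO[Si](c3ccccc3)(c3ccccc3)C(C)(C)C)CC(=O)[C@@H]12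
F5 | step 20 | (2S,6R,7R,8R)-15-acetoxy-2-(tert-butyldimethylsilyloxy)-14-(tert-butyldiphenylsilyloxy)-8-hydroxygermacra-1(10)E,4E,11(13)-trien-12,6-olide | C=C1C(=O)O[C@@H]2/C=C(/COC(C)=O)C[C@H](O[Si](C)(C)C(C)(C)C)/C=C(/CO[Si](c3ccccc3)(c3ccccc3)C(C)(C)C)C[C@@H](O)[C@@H]12
F6 | step 10 | ethyl (5S)-5-{(1E)-2-[(tert-butyldiphenylsilyloxy)methyl]-4-(4-methoxybenzyloxy)but-1-enyl}-2-oxotetrahydrofuran-3-carboxylate (C3 epimers) | CCOC(=O)C1C[C@H](OC1=O)/C=C(/CO[Si](c1ccccc1)(c1ccccc1)C(C)(C)C)CCOCc1ccc(OC)cc1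
F7 | step 10 | (5S)-5-{(1E)-2-[(tert-butyldiphenylsilyloxy)methyl]-4-(4-methoxybenzyloxy)but-1-enyl}dihydrofuran-2(3H)-one | O=C1CC[C@H](O1)/C=C(/CO[Si](c1ccccc1)(c1ccccc1)C(C)(C)C)CCOCc1ccc(OC)cc1
F8 | step 10 | (5S)-5-{(1E)-2-[(tert-butyldiphenylsilyloxy)methyl]-4-(4-methoxybenzyloxy)but-1-enyl}-3-[(2S)-1-hydroxy-2-(triethylsilyloxy)but-3-enyl]dihydrofuran-2(3H)-one (diastereomer mixture at the two new centres) | C=C[C@H](O[Si](CC)(CC)CC)C(O)C1C[C@H](OC1=O)/C=C(/CO[Si](c1ccccc1)(c1ccccc1)C(C)(C)C)CCOCc1ccc(OC)cc1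
F9 | step 10 | methanesulfonate of F8 (not isolated) | C=C[C@H](O[Si](CC)(CC)CC)C(OS(C)(=O)=O)C1C[C@H](OC1=O)/C=C(/CO[Si](c1ccccc1)(c1ccccc1)C(C)(C)C)CCOCc1ccc(OC)cc1
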